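**The charges.** A small charge, 0.075 M of substrate under held gas, gave the spring run, and 0.11 M gave the dusk run. From these I had to reckon a flask of 0.15 M.

| flask | substrate | gas | remark | time |
|---|---|---|---|---|
| spring | 0.075 M | 15 mM (held) | run made earlier |  |
| dusk | 0.11 M | 15 mM (held) | run made earlier |  |
| flask | 0.15 M | 15 mM (held) |  | 8.0 min |

- spring (time / min: target / %, isomer of the product / %): 0.417: 5.3, 2.4; 0.667: 6.4, 4.4; 1.33: 12.8, 9.3; 2.50: 17.7, 19.2; 5.00: 15.6, 32.7
- dusk (time / min: target / %, isomer of the product / %): 1.00: 7.4, 5.1; 2.00: 12.6, 11.9; 3.00: 16.0, 18.7; 4.00: 15.5, 24.7; 5.00: 15.5, 28.7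

(standard deviation of a reading: 0.5 percentage points)

- ratio of target to isomer of the product at 8.0 s
- ratio of target to isomer of the product at 8.0 min

- the earlier runs were read with a standard deviation of 0.5 percentage points
- at the start none of the gas is in solution

**Main step.** I began with substrate going down two parallel branches of one order, to target and to isomer of the product. Such a pair keeps their ratio constant, and a ratio of 1 is the symmetric case of equal branches. The spring run read 2.21 at 0.417 min. The two runs read close together near the same time: the dusk run read 1.45 at 1.00 min, while the spring run read 1.45 at 0.667 min and 1.38 at 1.33 min.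

**One drain.** Next I let target drain while the branches ran, so the ratio had to fall. In the spring run it crossed 1 and read 0.477 at 5.00 min, an average logarithmic fall of 0.334 min⁻¹ between these two readings. Running that back to 8.0 s gave 2.43. I named this the split, the early ratio of target to isomer of the product, or selectivity factor of the branches.

**The rest.** The last two dusk readings gave a fall of 0.150 min⁻¹, less than the spring average of 0.334 min⁻¹, though the two figures come from different runs and spans and carry the scatter of the readings. Continuing the last dusk ratio at that pace to 8.0 min gave 0.344, my own rough estimate for the flask.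

**The forecast.** It gave 2.2 at 8.0 s, on this ground: “At 8 s almost no drain has happened”. For 8.0 min it gave 0.43. My early figure stood above it and my late figure below it.

**The flask.** It gave 2.41 at 8.0 s and 0.383 at 8.0 min, so the forecast held.

    substrate + coupling partner ⇌ target (K = 69.6 M⁻¹, k = 1.53 M⁻¹ s⁻¹)
    substrate + coupling partner ⇌ isomer of the product (K = 202 M⁻¹, k = 0.590 M⁻¹ s⁻¹)
    target → over-reaction product (k = 0.00440 s⁻¹)
    gas ⇌ coupling partner, rate k4*(csat - [coupling partner]) (kL = 0.0260 s⁻¹)
    substrate ⇌ dormant form (K = 0.350, k = 0.0866 s⁻¹)

**The split again.** In this flask, target and isomer of the product stood level at 2.17 min, each at 10.8%, where the ratio crossed 1. By 8.0 min this flask kept 0.158 of the split. The flask charged with 0.60 M gave 2.39 at 8.0 s, matching the split, and kept 0.187 of it, a ratio of 0.454 at 8.0 min.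

The runs are simulated with made-up constants; noise was put on by code.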